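Everything rests on the C3–C3a bond. C3 of the furan carries the formyl carbon and C3a of the fused benzene ring (ring A), and C3a lies between two oxygenated carbons, C4 and C7a. A 1,2-shift induced by trivalent iodine moves a symmetrical 2,6-dioxygenated aryl group from the β carbon (future CHO) to the α carbon (future C3) of a chalcone, giving the 2-aryl-3-formyl carbon pattern as a keto acetal in one operation. The precursor is an E-chalcone with a bis-MOM phloroglucinol ring on the β carbon and the tosylated 2-aryl ring (ring B) on the carbonyl. Acid then closes the furan through either phenol; a late Claisen rearrangement places prenyl at C5.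

Key step: step 5

Remark: compounds 8, 9, 11, 12 and 13 are racemic (13 also a cis/trans mixture) and are drawn without stereodescriptors, because their stereocentres vanish before the target, which has none. "Tosyloxy" stands for 4-methylbenzenesulfonyloxy.

Step 1
Reactants: 1 5-methoxyresorcinol
Product: 2 1-methoxy-3,5-bis(methoxymethoxy)benzene
Conditions: MOMCl, i-Pr2NEt, CH2Cl2, 0 °C to rt
Reagents that add atoms: chloromethyl methyl ether, COCCl
Why: Williamson-type O-alkylation of the two equivalent phenols with the reactive α-chloro ether under amine base should give the bis-MOM ether, whose MOM groups later direct the lithiation and mask the phenols from the oxidant.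

Step 2
Reactants: 2 1-methoxy-3,5-bis(methoxymethoxy)benzene
Product: 4 4-methoxy-2,6-bis(methoxymethoxy)benzaldehyde, via aryllithium 3 (not isolated)
Conditions: n-BuLi, TMEDA, THF, 0 °C; then DMF, 0 °C to rt; aq. NH4Cl
Reagents that add atoms: N,N-dimethylformamide, CN(C)C=O
Why: Directed ortho-metalation followed by formylation with DMF, in which the C–H between the two MOM ethers is doubly chelated and should be lithiated in preference to the positions flanked by OMOM and OMe.

Step 3
Reactants: 5 4'-hydroxy-2'-methoxyacetophenone
Product: 6 4-acetyl-3-methoxyphenyl 4-methylbenzenesulfonate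
Conditions: TsCl, Et3N, DMAP (cat.), CH2Cl2, 0 °C to rt
Reagents that add atoms: p-toluenesulfonyl chloride, Cc1ccc(cc1)S(=O)(=O)Cl
Why: O-sulfonylation of the only phenol gives an aryl tosylate that should withstand acid, the trivalent iodine oxidant, hydrogenation and heat, and that hydroxide can cleave at the very end.

Step 4
Reactants: 6 4-acetyl-3-methoxyphenyl 4-methylbenzenesulfonate; 4 4-methoxy-2,6-bis(methoxymethoxy)benzaldehyde
Product: 10 (E)-3-[4-methoxy-2,6-bis(methoxymethoxy)phenyl]-1-(2-methoxy-4-tosyloxyphenyl)prop-2-en-1-one, via lithium enolate 7 (not isolated), via lithium aldolate 8 (not isolated), via benzylic mesylate 9 (not isolated)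
Conditions: LiN(SiMe3)2, THF, −78 °C; then 4, −78 °C; then MsCl, Et3N, −78 °C to rt
Reagents that add atoms: none
Why: A directed aldol addition of the kinetic lithium enolate, followed by mesylation of the aldolate and E1cB elimination, is a hydroxide-free equivalent of the Claisen–Schmidt condensation, chosen because hydroxide or alkoxide would attack the aryl sulfonate activated by the para acyl group; the racemic carbinol centre of 8 and 9 is lost and the conjugated E-alkene should form under thermodynamic control.

Step 5
Reactants: 10 (E)-3-[4-methoxy-2,6-bis(methoxymethoxy)phenyl]-1-(2-methoxy-4-tosyloxyphenyl)prop-2-en-1-one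
Product: 11 3,3-dimethoxy-2-[4-methoxy-2,6-bis(methoxymethoxy)phenyl]-1-(2-methoxy-4-tosyloxyphenyl)propan-1-one
Conditions: PhI(OH)OTs, MeOH, 0 °C to rt; then aq. NaHCO3
Reagents that add atoms: methanol, CO
Why: Methanol adds to the β carbon of the enone, where positive charge is stabilised by the three ring oxygens, and the trivalent iodine reagent bonds to the α carbon of the enol so formed; the trioxygenated aryl group then shifts from the β to the α carbon through a phenonium ion as iodobenzene departs, and the oxocarbenium ion left at the old β carbon takes up a second methanol to give the dimethyl acetal. The closest known reaction type is the oxidative 1,2-aryl migration of chalcones to 1,2-diaryl-3,3-dimethoxypropan-1-ones with PhI(OH)OTs or Tl(NO3)3 in methanol (the isoflavone-type rearrangement), which is also known for chalcones with a MOM-protected 2-hydroxyaryl group on the β carbon. This step forms the C3–C3a bond of the future benzofuran and closes no ring; the furan is closed in step 6 by O1–C2 bond formation. The one new stereocentre, C2 of the propanone, forms as a racemate, needs no control and disappears on aromatisation. The step needs migration of the donor-rich aryl group and not of the aroyl group, and it needs both rings to escape oxidation; the first is secured by regioselective methanol addition at the benzylic β carbon and the high migratory aptitude of the trioxygenated ring, the second by MOM masking of the phenols and by the sulfonate and carbonyl groups that deactivate ring B.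

Step 6
Reactants: 11 3,3-dimethoxy-2-[4-methoxy-2,6-bis(methoxymethoxy)phenyl]-1-(2-methoxy-4-tosyloxyphenyl)propan-1-one
Product: 14 4-hydroxy-6-methoxy-2-(2-methoxy-4-tosyloxyphenyl)benzofuran-3-carbaldehyde, via diphenol keto acetal 12 (not isolated), via cyclic mixed acetal 13 (not isolated)
Conditions: p-TsOH·H2O, (CF3)2CHOH, rt
Reagents that add atoms: water, O
Why: Strong acid in the ionising but weakly nucleophilic fluoro alcohol removes both MOM groups and lets the mixed acetal 13 (formed first by phenol attack on the acetal carbon) reopen instead of losing methanol, so that either of the two equivalent phenols should add 5-exo-trig to the protonated ketone, the hemiketal dehydrates to the aromatic furan and the acetal is hydrolysed to the aldehyde, a known acid-mediated cyclodehydration of 2-(2-hydroxyaryl)-3,3-dimethoxy ketones to 2-aryl-3-formylbenzofurans.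

Step 7
Reactants: 14 4-hydroxy-6-methoxy-2-(2-methoxy-4-tosyloxyphenyl)benzofuran-3-carbaldehyde; 15 3-chloro-3-methylbut-1-yne
Product: 16 6-methoxy-2-(2-methoxy-4-tosyloxyphenyl)-4-(2-methylbut-3-yn-2-yloxy)benzofuran-3-carbaldehyde
Conditions: DBU, CuCl2 (cat.), MeCN, 0 °C to rt
Reagents that add atoms: none
Why: Copper-catalysed propargylic etherification, in which the copper acetylide of 15 ionises to an allenylidene-type electrophile that the DBU-generated phenoxide of the single free OH should capture at the tertiary carbon, a bond that plain SN2 alkylation could not make.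

Step 8
Reactants: 16 6-methoxy-2-(2-methoxy-4-tosyloxyphenyl)-4-(2-methylbut-3-yn-2-yloxy)benzofuran-3-carbaldehyde
Product: 17 6-methoxy-2-(2-methoxy-4-tosyloxyphenyl)-4-(2-methylbut-3-en-2-yloxy)benzofuran-3-carbaldehyde
Conditions: H2 (1 atm), Pd/CaCO3 poisoned with Pb(OAc)2 (Lindlar catalyst), quinoline, EtOAc, rt
Reagents that add atoms: none
Why: Lindlar semihydrogenation, in which the terminal alkyne binds the poisoned palladium surface far more strongly than the alkene product, so reduction should stop at the 1,1-dimethylallyl ether without touching the aldehyde, the furan or the sulfonate.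

Step 9
Reactants: 17 6-methoxy-2-(2-methoxy-4-tosyloxyphenyl)-4-(2-methylbut-3-en-2-yloxy)benzofuran-3-carbaldehyde
Product: 18 4-hydroxy-6-methoxy-2-(2-methoxy-4-tosyloxyphenyl)-5-(3-methylbut-2-enyl)benzofuran-3-carbaldehyde
Conditions: PhNEt2, 130 °C
Reagents that add atoms: none
Why: Aromatic Claisen rearrangement, a [3,3]-sigmatropic shift in which the CH2 terminus of the tertiary allyl ether bonds to C5, the only ortho carbon that carries hydrogen (the other is the ring-fusion carbon C3a), and rearomatisation should give the 4-hydroxy-5-prenyl pattern while the amine solvent suppresses acid-catalysed chroman formation.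

Step 10
Reactants: 18 4-hydroxy-6-methoxy-2-(2-methoxy-4-tosyloxyphenyl)-5-(3-methylbut-2-enyl)benzofuran-3-carbaldehyde
Product: 19 4-hydroxy-2-(4-hydroxy-2-methoxyphenyl)-6-methoxy-5-(3-methylbut-2-enyl)benzofuran-3-carbaldehyde (the target)
Conditions: KOH, 1,4-dioxane/H2O, 60 °C; then dilute HCl
Reagents that add atoms: none
Why: Hydrolytic cleavage of the aryl sulfonate by hydroxide attack at sulfur, in which the 4-OH is deprotonated first so that the phenoxide shields the formyl group and C2 from hydroxide, and the prenyl alkene is inert to base.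

Compound list
1 | 5-methoxyresorcinol | COc1cc(O)cc(O)c1 | starting material
2 | 1-methoxy-3,5-bis(methoxymethoxy)benzene | COCOc1cc(OC)cc(OCOC)c1 | intermediate
3 | 2-lithio-5-methoxy-1,3-bis(methoxymethoxy)benzene (aryllithium, formed in situ) | [Li]c1c(OCOC)cc(OC)cc1OCOC | intermediate
4 | 4-methoxy-2,6-bis(methoxymethoxy)benzaldehyde | COCOc1cc(OC)cc(OCOC)c1C=O | intermediate
5 | 4'-hydroxy-2'-methoxyacetophenone | CC(=O)c1ccc(O)cc1OC | starting material
6 | 4-acetyl-3-methoxyphenyl 4-methylbenzenesulfonate | CC(=O)c1ccc(OS(=O)(=O)c2ccc(C)cc2)cc1OC | intermediate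
7 | lithium enolate of 6 (formed in situ) | [Li]OC(=C)c1ccc(OS(=O)(=O)c2ccc(C)cc2)cc1OC | intermediate
8 | lithium aldolate from 7 and 4 (racemic, formed in situ) | [Li]OC(CC(=O)c1ccc(OS(=O)(=O)c2ccc(C)cc2)cc1OC)c1c(OCOC)cc(OC)cc1OCOC | intermediate
9 | benzylic mesylate of the aldol adduct (racemic, formed in situ) | CS(=O)(=O)OC(CC(=O)c1ccc(OS(=O)(=O)c2ccc(C)cc2)cc1OC)c1c(OCOC)cc(OC)cc1OCOC | intermediate
10 | (E)-3-[4-methoxy-2,6-bis(methoxymethoxy)phenyl]-1-(2-methoxy-4-tosyloxyphenyl)prop-2-en-1-one | COCOc1cc(OC)cc(OCOC)c1/C=C/C(=O)c1ccc(OS(=O)(=O)c2ccc(C)cc2)cc1OC | intermediate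
11 | 3,3-dimethoxy-2-[4-methoxy-2,6-bis(methoxymethoxy)phenyl]-1-(2-methoxy-4-tosyloxyphenyl)propan-1-one (racemic) | COCOc1cc(OC)cc(OCOC)c1C(C(OC)OC)C(=O)c1ccc(OS(=O)(=O)c2ccc(C)cc2)cc1OC | intermediate
12 | 2-(2,6-dihydroxy-4-methoxyphenyl)-3,3-dimethoxy-1-(2-methoxy-4-tosyloxyphenyl)propan-1-one (diphenol keto acetal, racemic, formed in situ) | COC(OC)C(c1c(O)cc(OC)cc1O)C(=O)c1ccc(OS(=O)(=O)c2ccc(C)cc2)cc1OC | intermediate
13 | 4-hydroxy-2,6-dimethoxy-3-(2-methoxy-4-tosyloxybenzoyl)-2,3-dihydrobenzofuran (cyclic mixed acetal, racemic cis/trans mixture, formed in situ) | COC1Oc2cc(OC)cc(O)c2C1C(=O)c1ccc(OS(=O)(=O)c2ccc(C)cc2)cc1OC | intermediate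
14 | 4-hydroxy-6-methoxy-2-(2-methoxy-4-tosyloxyphenyl)benzofuran-3-carbaldehyde | COc1cc(OS(=O)(=O)c2ccc(C)cc2)ccc1-c1oc2cc(OC)cc(O)c2c1C=O | intermediate
15 | 3-chloro-3-methylbut-1-yne | CC(C)(Cl)C#C | starting material
16 | 6-methoxy-2-(2-methoxy-4-tosyloxyphenyl)-4-(2-methylbut-3-yn-2-yloxy)benzofuran-3-carbaldehyde | C#CC(C)(C)Oc1cc(OC)cc2oc(-c3ccc(OS(=O)(=O)c4ccc(C)cc4)cc3OC)c(C=O)c12 | intermediate
17 | 6-methoxy-2-(2-methoxy-4-tosyloxyphenyl)-4-(2-methylbut-3-en-2-yloxy)benzofuran-3-carbaldehyde | C=CC(C)(C)Oc1cc(OC)cc2oc(-c3ccc(OS(=O)(=O)c4ccc(C)cc4)cc3OC)c(C=O)c12 | intermediate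
18 | 4-hydroxy-6-methoxy-2-(2-methoxy-4-tosyloxyphenyl)-5-(3-methylbut-2-enyl)benzofuran-3-carbaldehyde | COc1cc(OS(=O)(=O)c2ccc(C)cc2)ccc1-c1oc2cc(OC)c(CC=C(C)C)c(O)c2c1C=O | intermediate
19 | 4-hydroxy-2-(4-hydroxy-2-methoxyphenyl)-6-methoxy-5-(3-methylbut-2-enyl)benzofuran-3-carbaldehyde | COc1cc(O)ccc1-c1oc2cc(OC)c(CC=C(C)C)c(O)c2c1C=O | target

Total step count: 10. Longest linear sequence: 9 steps (steps 1, 2 and 4 to 10, from 1 to 19).

Steps most likely to fail

Step 5. The oxidant may attack the very electron-rich trioxygenated ring directly (ring oxidation or aryliodonium formation). Alternatively, the sulfonic acid released may strip a MOM group, after which the freed phenol is oxidised faster than the aryl group migrates. The fallback reaches the same carbon connectivity by an acyl shift instead of an aryl shift and avoids trivalent iodine altogether. It sets out from 10. Weitz–Scheffer epoxidation with t-BuOOH and DBU in CH2Cl2 should give the racemic trans-epoxy ketone F1. BF3·OEt2 in CH2Cl2 at −78 °C should open the epoxide at the benzylic carbon and trigger a Meinwald-type 1,2-shift of the aroyl group, giving the β-keto aldehyde F2, in which the trioxygenated aryl group, the aroyl group and the formyl group sit on one carbon as in 11. F2 is then treated with p-TsOH·H2O in (CF3)2CHOH as in step 6 and comes back to the route at 14.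

Step 6. The cyclic mixed acetal 13 may lose methanol irreversibly before it reopens, which closes the furan onto the formyl-level carbon and gives the isomeric 3-aroylbenzofuran. The fallback masks that carbon as a dithioacetal that does not ionise under protic acid, so that only the ketone can be attacked. It sets out from 11. Ethane-1,2-dithiol and BF3·OEt2 in CH2Cl2 at 0 °C should exchange the dimethyl acetal for a 1,3-dithiolane and cleave both MOM ethers, giving the dithiolane diphenol ketone F3. p-TsOH in toluene at 80 °C should then cyclodehydrate F3 to the 3-(1,3-dithiolan-2-yl)benzofuran F4. MeI and CaCO3 in aqueous MeCN should release the aldehyde, and the sequence comes back to the route at 14.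

Step 7. O-alkylation of the hydrogen-bonded 4-OH, which is crowded by the neighbouring 3-formyl group, with a tertiary electrophile may stall, or elimination of HCl from 15 may consume the reagent first. The fallback sets out from 14 and uses a Tsuji–Trost O-allylation with tert-butyl 2-methylbut-3-en-2-yl carbonate and Pd(PPh3)4 in THF at 0 °C. The phenoxide should attack the more substituted terminus of the π-allyl complex under kinetic control, giving the 1,1-dimethylallyl ether directly. The sequence comes back to the route at 17, so step 8 is no longer needed; no compound outside the list is made (F0).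

Further compounds
F1 | step 5 | trans-2,3-epoxy-3-[4-methoxy-2,6-bis(methoxymethoxy)phenyl]-1-(2-methoxy-4-tosyloxyphenyl)propan-1-one (racemic, one enantiomer drawn) | O=C(c1ccc(OS(=O)(=O)c2ccc(C)cc2)cc1OC)[C@@H]1O[C@H]1c1c(OCOC)cc(OC)cc1OCOC
F2 | step 5 | 2-[4-methoxy-2,6-bis(methoxymethoxy)phenyl]-3-(2-methoxy-4-tosyloxyphenyl)-3-oxopropanal (racemic, largely enolised) | COCOc1cc(OC)cc(OCOC)c1C(C=O)C(=O)c1ccc(OS(=O)(=O)c2ccc(C)cc2)cc1OC
F3 | step 6 | 2-(2,6-dihydroxy-4-methoxyphenyl)-2-(1,3-dithiolan-2-yl)-1-(2-methoxy-4-tosyloxyphenyl)ethanone (racemic) | COc1cc(O)c(C(C2SCCS2)C(=O)c2ccc(OS(=O)(=O)c3ccc(C)cc3)cc2OC)c(O)c1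
F4 | step 6 | 3-(1,3-dithiolan-2-yl)-4-hydroxy-6-methoxy-2-(2-methoxy-4-tosyloxyphenyl)benzofuran | COc1cc(OS(=O)(=O)c2ccc(C)cc2)ccc1-c1oc2cc(OC)cc(O)c2c1C1SCCS1
F0 | step 7 | none | none
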